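Remark on the chemistry: the target has no stereocentre and rotation about the two aryl–oxygen bonds is taken to be fast, so no configuration has to be set. Compound 15 is used as the racemate because its only stereocentre is destroyed in step 8. The structures of the key-step precursor 11, of 15 and of the key-step product 20 were checked atom by atom against the bond mapping and are used unchanged. What is changed is the chemistry after the ring is built: no Lewis-acid formylation and no chlorite oxidation is run while the ortho-hydroxybenzyl silyl ether and the free phenol are present.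

## Structural features

The target consists of two hexasubstituted benzene rings joined only through an ether oxygen. Ring A carries C1 CO2Me, C2 Me, C3 O-aryl, C4 OH, C5 Me and C6 OH. Ring B carries C1' O-aryl, C2' CHO, C3' OH, C4' Cl, C5' Me and C6' CO2H. All four carbons ortho to the ether oxygen (C2, C4, C2', C6') are substituted, so the C3–O–C1' linkage is a tetra-ortho-substituted diaryl ether. There are no stereocentres, so the problem is one of regiochemistry and functional-group compatibility. The fragile groups are the C2' aldehyde (a salicylaldehyde between the ether and the C3' hydroxyl), the three electron-rich phenols, the C4' aryl chloride (which rules out hydrogenolysis), and the ring A methyl ester, which must survive while the C6' acid is made free. The real difficulty is twofold: forming the crowded C3–O–C1' bond, and placing six different substituents on ring B, three of them carbon groups at three different oxidation levels. The key step exploits the fact that ring B is a resorcinol monoether. C1' (ether) and C3' (hydroxyl) are meta with the carbon-bearing C2' between them, and chlorine sits on C4' next to the hydroxyl. The C1'–C2' pair therefore maps onto an ynol ether and the C3'–C4'–C5'–C6' chain onto a chlorovinylketene.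

## Logic of the disconnections

**27 to 26.** The three O–benzyl bonds (at C4 and C6 of ring A and at C3' of ring B) are cut last. Keeping all phenols masked until the end removes acidic, oxidisable and chelating hydroxyls from every organometallic and oxidation step. The demand on the forward step is a cleavage that spares the aryl chloride, the aldehyde and the methyl ester, which points to a Lewis acid and not to hydrogen.

**26 to 25 to 24.** No skeletal bond is cut. The C2' formyl group is taken back to the primary alcohol and then to its silyl ether (O–Si bond). An aldehyde could not coexist with the organomagnesium step that installs C6', so C2' travels at the alcohol level. The forward steps must remove the silyl group without a free benzylic alkoxide and oxidise a benzylic alcohol next to a free acid.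

**24 to 22 (through 23), 22 to 21, 21 to 20.** The C6'–CO2H bond is cut to an aryl-metal and CO2, then the C3'–O-benzyl bond and the C6'–I bond. C6' is the only unsubstituted carbon of ring B and is para to the phenol, so an electrophile has one site only. Carboxylation gives the acid directly at the right oxidation level and keeps it distinct from the ring A ester and from C2'. The gain is that 20 needs only a C–H at C6'. The demands are a neutral halogenation, and a halogen–metal exchange that is faster than attack on the ester.

**20 to 11 plus 15.** The bonds C2'–C3', C1'–C6' and C3'–C4' are cut, so ring B disappears. The ether oxygen is then attached to an alkyne carbon and never to a preformed crowded arene, and the meta relation of ether and hydroxyl follows from the polarity of the ynol ether. The simplification is large: a hexasubstituted ring becomes a four-carbon ketone and an alkyne. The forward step needs a clean thermal cascade and a single orientation in the (2+2) event.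

**15 to 14 to 12 plus 13.** One C–Cl bond of 14 is exchanged for C–H, then the two ring bonds C1–C2 and C3–C4 of the cyclobutenone are cut to an alkyne and dichloroketene. Both components are bulk chemicals. The forward demands are the orientation of the ketene addition and a reduction that stops after one chlorine.

**11 to 7 (through 8, 9, 10).** The C(sp)–CH2 bond and the O–Si bond are cut, leaving an aryloxyacetylide, formaldehyde and a silyl chloride. The dichlorovinyl ether is a stable, storable acetylide precursor. The forward step must generate the acetylide without harming the ring A ester, and must not expose the free ynol-ether carbinol to acid.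

**7 to 5 plus 6.** The O–C(vinyl) bond is cut. Adding a phenoxide to a small linear electrophile is insensitive to the two ortho substituents of 5, which is the whole point of routing the ether oxygen this way.

**5 to 3 (through 4), 3 to 2, 2 to 1.** The C5–O bond is traced to a C5–CHO bond by aryl migration, the benzyl ethers are removed, and the C5–CHO bond is cut. C5 is the only free position of 1, so the formylation has one outcome. The forward order (formylate, then benzylate, then oxidise) keeps the Lewis acid away from benzyl ethers.

## Other disconnections considered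

**Alternative 1:** Ring B is cut at C4'–C5' and C2'–C3'. C1', C2', C5' and C6' then come from the pyranone A1 (a 4-aryloxy-6-methyl-2-pyranone-5-carboxylate carrying the ring A residue of 5), and C3' and C4' come from the chloroketene acetal A2.

- Forward step: an inverse-demand Diels–Alder reaction, loss of CO2 from the bridged lactone and loss of methanol would give the benzoate A3.
- In favour: the orientation is set by polarity, since C6 of A1 (beta to the ester) is the electrophilic terminus and takes the chlorinated carbon. Only methanol can be eliminated in the aromatisation, because the acetal carbon has no hydrogen, so chlorine is retained.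
- Point on which it is better: A3 already carries the C6' carboxyl carbon at the correct oxidation level. The chosen plan spends steps 9 to 11 on this.
- Point on which it is equal: ring B is again built on the ether oxygen, and both are pericyclic cascades with built-in regiocontrol.
- Against: C2' is left as C–H between two oxygen substituents and must be formylated late on a ring that carries esters and benzyl ethers. The C3' oxygen arrives as a methyl ether needing its own cleavage. The 4-aryloxy donor and the C6 methyl of A1 both slow the cycloaddition, so forcing temperatures are expected, at which A2 may polymerise.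
- Step economy: A1 and A2 each need several steps, which should roughly cancel the steps saved.

**Alternative 2:** Ring A is cut at C1–C2 and C4–C5.

- Forward step: the crotonate A5, made from the fully substituted ring B phenol A4, would accept C2 of the keto ester A6 in a Michael addition. A Dieckmann-type closure of the keto ester gamma carbon onto the crotonate ester would give the dione A7, which must then be dehydrogenated to the resorcinol.
- Point on which it is better: ring A with its complete substitution pattern comes from two simple acyclic pieces in one annulation. The chosen plan needs three steps to functionalise 1.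
- Point on which it is equal: the ether oxygen is attached by substitution at an sp3 carbon, so no crowded aryl–oxygen coupling is needed.
- Against: the plan leaves the hexasubstituted ring B, which is the harder half, entirely to a separate synthesis of A4. A5 is a beta-methyl, alpha-donor-substituted acceptor and should be sluggish. The Michael step is reversible.
- Specific hazard: A7 stands at the oxidation level from which loss of the ring B phenoxide alone would give an aromatic ring, namely 1. Aromatisation by elimination therefore competes in principle with the desired dehydrogenation.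
- Overall: the sequence is expected to be longer and mechanistically less secure than the chosen plan.

**Alternative 3:** The C1'–O bond and the C2'–carboxyl bond are cut.

- Forward step: fluoride would release the aryne A9 from the ortho-silylaryl triflate A8 under CO2. Phenol 5, as its caesium salt formed in the flask, would add at C1', and the C2' aryl anion would be carboxylated to give A10.
- Point on which it is better: convergence. The two rings are joined and a carbon substituent is introduced in one mild operation.
- Point on which it is equal: the crowded phenoxide only has to attack a very reactive, unhindered electrophile, just as in the vinylation of the chosen plan. The methoxy group next to the aryne directs the nucleophile to the distal carbon, which is the required orientation.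
- Against: the oxidation levels come out inverted. C2' receives an acid where an aldehyde is needed, and C6' stays C–H where the acid is needed. One carboxyl must be reduced in the presence of the ring A ester, and a second must still be introduced as in the chosen plan. Proton capture by the aryl anion and carbonate formation at the phenoxide compete with the three-component path. A8 is itself a pentasubstituted benzene requiring a multi-step synthesis.
- Overall: the number of steps after the key step would not be lower than in the chosen plan.

Key step: step 8

## Route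

**Step 1**
Reactants: 1 methyl 2,4-dihydroxy-3,6-dimethylbenzoate (methyl beta-orsellinate)
Product: 2 methyl 5-formyl-2,4-dihydroxy-3,6-dimethylbenzoate
Conditions: Cl2CHOMe, TiCl4, CH2Cl2, 0 °C to rt; then aq. HCl
Reagents that add atoms: dichloromethyl methyl ether, COC(Cl)Cl; water, O
Why: Rieche formylation; C5 is the only unsubstituted ring carbon, ortho to the C4 hydroxyl and para to the C2 hydroxyl, and the titanium phenoxide delivers the electrophile there; it is run before benzylation because TiCl4 would cleave a benzyl ether ortho to the ester.

**Step 2**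
Reactants: 2 methyl 5-formyl-2,4-dihydroxy-3,6-dimethylbenzoate
Product: 3 methyl 2,4-bis(benzyloxy)-5-formyl-3,6-dimethylbenzoate
Conditions: BnBr, K2CO3, DMF, 60 °C
Reagents that add atoms: benzyl bromide, BrCc1ccccc1
Why: Williamson ether synthesis; both phenols are hydrogen-bonded to ortho carbonyl groups, hence DMF and warming; the aldehyde has no alpha hydrogen and the hindered ester is inert to carbonate.

**Step 3**
Reactants: 3 methyl 2,4-bis(benzyloxy)-5-formyl-3,6-dimethylbenzoate
Product: 5 methyl 2,4-bis(benzyloxy)-5-hydroxy-3,6-dimethylbenzoate, via aryl formate 4 (not isolated)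
Conditions: mCPBA, CH2Cl2, 0 °C to rt; aq. NaHCO3 wash; then K2CO3 (cat.), MeOH, rt
Reagents that add atoms: meta-chloroperoxybenzoic acid, OOC(=O)c1cccc(Cl)c1
Why: Baeyer–Villiger (Dakin-type) oxidation; the aryl group with ortho and para benzyloxy donors migrates in preference to hydrogen to give formate 4, which is methanolysed without change to the methyl ester because transesterification with methanol is degenerate.

**Step 4**
Reactants: 5 methyl 2,4-bis(benzyloxy)-5-hydroxy-3,6-dimethylbenzoate; 6 trichloroethylene
Product: 7 methyl 2,4-bis(benzyloxy)-5-{[(E)-1,2-dichloroethenyl]oxy}-3,6-dimethylbenzoate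
Conditions: K2CO3, DMF, 70 °C, argon
Reagents that add atoms: none
Why: Base-mediated vinylation of a phenol; carbonate converts 6 into dichloroacetylene in the flask and the phenoxide adds anti to give the (E)-dichlorovinyl ether; the electrophile is small and linear, so the two ortho substituents of 5 do not interfere.

**Step 5**
Reactants: 7 methyl 2,4-bis(benzyloxy)-5-{[(E)-1,2-dichloroethenyl]oxy}-3,6-dimethylbenzoate
Product: 11 methyl 2,4-bis(benzyloxy)-5-{[3-(tert-butyldimethylsilyloxy)prop-1-yn-1-yl]oxy}-3,6-dimethylbenzoate, via chloroalkynyl ether 8 (not isolated), via lithium acetylide 9 (not isolated), via lithium alkoxide 10 (not isolated)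
Conditions: n-BuLi (2.1 equiv), Et2O, −78 to −40 °C; (CH2O)n, −40 to 0 °C; TBSCl, DMAP (cat.), THF, 0 °C to rt
Reagents that add atoms: formaldehyde (from paraformaldehyde), C=O; tert-butyldimethylsilyl chloride, CC(C)(C)[Si](C)(C)Cl
Why: Dehydrochlorination and chlorine–lithium exchange give acetylide 9, which adds to formaldehyde (acetylide addition to an aldehyde) and is silylated in the same flask so that the acid-sensitive free carbinol of an ynol ether is never handled; the methyl ester is shielded by its two ortho substituents and sees butyllithium only at or below −40 °C.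

**Step 6**
Reactants: 12 propyne; 13 trichloroacetyl chloride
Product: 14 4,4-dichloro-3-methylcyclobut-2-en-1-one
Conditions: Zn–Cu couple, Et2O–DME, propyne (excess, condensed), slow addition of 13, 0 °C to rt, dry-ice condenser
Reagents that add atoms: none
Why: (2+2) cycloaddition of dichloroketene, formed by zinc dechlorination of 13, to the alkyne; the terminal alkyne carbon bonds to the ketene carbonyl carbon, placing methyl at C3 and CCl2 at C4, and DME ties up ZnCl2 so that allylic chlorine migration is suppressed.

**Step 7**
Reactants: 14 4,4-dichloro-3-methylcyclobut-2-en-1-one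
Product: 15 4-chloro-3-methylcyclobut-2-en-1-one (racemic)
Conditions: Zn dust (1.05 equiv), AcOH, TMEDA, EtOH, −10 to 0 °C
Reagents that add atoms: none
Why: Reductive dehalogenation of an alpha,alpha-dichloroketone with zinc; with one equivalent at low temperature the reaction should stop at the monochloride because the second reduction is slower, and TMEDA complexes the zinc salts that would promote chlorine migration; the new stereocentre is formed racemic and is irrelevant.

**Step 8**
Reactants: 11 methyl 2,4-bis(benzyloxy)-5-{[3-(tert-butyldimethylsilyloxy)prop-1-yn-1-yl]oxy}-3,6-dimethylbenzoate; 15 4-chloro-3-methylcyclobut-2-en-1-one (racemic)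
Product: 20 methyl 2,4-bis(benzyloxy)-5-[2-{[(tert-butyldimethylsilyl)oxy]methyl}-4-chloro-3-hydroxy-5-methylphenoxy]-3,6-dimethylbenzoate, via chlorovinylketene 16 (not isolated), via vinylcyclobutenone 17 (not isolated), via dienylketene 18 (not isolated), via cyclohexadienone 19 (not isolated)
Conditions: 15 (1.5 equiv), PhMe, 85 °C, sealed tube, argon
Reagents that add atoms: none
Why: Danheiser benzannulation, the reaction of a cyclobutenone with a heteroatom-substituted alkyne, well established for alkoxy- and silyloxyalkynes and applied here to an aryloxyalkyne and a 4-chlorocyclobutenone. Heat opens 15 by 4π electrocyclic cleavage of its C(=O)–CHCl bond to the chlorovinylketene 16, with chlorine as a donor rotating outward, and the stereocentre of 15 is lost at this point. The ketene C=C of 16 and the triple bond of 11 then join in a (2+2) cycloaddition in which the CH2OSi-bearing alkyne carbon (future C2') bonds to the ketene carbonyl carbon (C3') and the oxygen-bearing carbon (C1') bonds to the ketene alpha carbon (C6'), giving 17. A second 4π opening of 17 gives the dienylketene 18, and its thermal disrotatory 6π electrocyclisation closes ring B by forming C3'–C4'. Tautomerisation of 19, driven by aromatisation, gives the phenol with chlorine fixed at C4'. Ring B is the only ring closed in the end and it is closed by 6π electrocyclisation; no stereocentre remains, since those of 17 and 19 are erased by ring opening and enolisation. The selectivity needed is the orientation of the (2+2) step, which is secured by the polarisation of the ynol ether: the oxygen lone pair makes the distal carbon the nucleophile. Reaction with the alkyne in preference to ketene dimerisation is helped by the slow thermal release of 16, and an aryl ynol ether cannot undergo the retro-ene loss of ketene that limits alkyl ynol ethers at this temperature.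

**Step 9**
Reactants: 20 methyl 2,4-bis(benzyloxy)-5-[2-{[(tert-butyldimethylsilyl)oxy]methyl}-4-chloro-3-hydroxy-5-methylphenoxy]-3,6-dimethylbenzoate
Product: 21 methyl 2,4-bis(benzyloxy)-5-[2-{[(tert-butyldimethylsilyl)oxy]methyl}-4-chloro-3-hydroxy-6-iodo-5-methylphenoxy]-3,6-dimethylbenzoate
Conditions: NIS (1.05 equiv), MeCN, 0 °C to rt, dark
Reagents that add atoms: N-iodosuccinimide, O=C1CCC(=O)N1I
Why: Electrophilic aromatic iodination; C6' is the only unsubstituted carbon of ring B and is para to the free phenol, ring A has no free position and the benzyl phenyl rings are not activated; the neutral conditions spare the ortho-hydroxybenzyl silyl ether, which a Lewis-acid formylation would ionise.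

**Step 10**
Reactants: 21 methyl 2,4-bis(benzyloxy)-5-[2-{[(tert-butyldimethylsilyl)oxy]methyl}-4-chloro-3-hydroxy-6-iodo-5-methylphenoxy]-3,6-dimethylbenzoate
Product: 22 methyl 2,4-bis(benzyloxy)-5-[3-(benzyloxy)-2-{[(tert-butyldimethylsilyl)oxy]methyl}-4-chloro-6-iodo-5-methylphenoxy]-3,6-dimethylbenzoate
Conditions: BnBr, K2CO3, DMF, rt to 40 °C
Reagents that add atoms: benzyl bromide, BrCc1ccccc1
Why: Williamson ether synthesis; masking the phenol lets the exchange of the next step run on a neutral arene and not on an electron-rich phenoxide, and silyl migration from the alkyl oxygen to the phenoxide is thermodynamically uphill.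

**Step 11**
Reactants: 22 methyl 2,4-bis(benzyloxy)-5-[3-(benzyloxy)-2-{[(tert-butyldimethylsilyl)oxy]methyl}-4-chloro-6-iodo-5-methylphenoxy]-3,6-dimethylbenzoate
Product: 24 4-(benzyloxy)-2-[2,4-bis(benzyloxy)-5-(methoxycarbonyl)-3,6-dimethylphenoxy]-3-{[(tert-butyldimethylsilyl)oxy]methyl}-5-chloro-6-methylbenzoic acid, via arylmagnesium chloride 23 (not isolated)
Conditions: i-PrMgCl·LiCl (1.2 equiv), THF, −20 to 0 °C; CO2 (g), −20 °C to rt; cold 1 M HCl to pH 3
Reagents that add atoms: carbon dioxide, O=C=O
Why: Iodine–magnesium exchange with the turbo Grignard reagent followed by carboxylation of 23; the exchange is assisted by the ortho aryloxy group and, at this temperature, tolerates the doubly ortho-substituted methyl ester, the aryl chloride and the ethers; the C6' acid is obtained directly, already distinct from the ring A ester.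

**Step 12**
Reactants: 24 4-(benzyloxy)-2-[2,4-bis(benzyloxy)-5-(methoxycarbonyl)-3,6-dimethylphenoxy]-3-{[(tert-butyldimethylsilyl)oxy]methyl}-5-chloro-6-methylbenzoic acid
Product: 25 4-(benzyloxy)-2-[2,4-bis(benzyloxy)-5-(methoxycarbonyl)-3,6-dimethylphenoxy]-5-chloro-3-(hydroxymethyl)-6-methylbenzoic acid
Conditions: Bu4NF, AcOH (1:1), THF, 0 °C to rt
Reagents that add atoms: none
Why: Fluoride-mediated desilylation of a primary silyl ether, buffered with acetic acid so that no free benzylic alkoxide is present; benzyl ethers, ester, acid and aryl chloride are inert, and the hydroxymethyl and carboxyl groups are meta and cannot lactonise.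

**Step 13**
Reactants: 25 4-(benzyloxy)-2-[2,4-bis(benzyloxy)-5-(methoxycarbonyl)-3,6-dimethylphenoxy]-5-chloro-3-(hydroxymethyl)-6-methylbenzoic acid
Product: 26 4-(benzyloxy)-2-[2,4-bis(benzyloxy)-5-(methoxycarbonyl)-3,6-dimethylphenoxy]-5-chloro-3-formyl-6-methylbenzoic acid
Conditions: Dess–Martin periodinane, CH2Cl2, 0 °C to rt
Reagents that add atoms: none
Why: Dess–Martin oxidation of a primary benzylic alcohol to the aldehyde; it tolerates the free carboxylic acid and cannot overoxidise, and with all phenols still benzylated there is no quinone formation.

**Step 14**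
Reactants: 26 4-(benzyloxy)-2-[2,4-bis(benzyloxy)-5-(methoxycarbonyl)-3,6-dimethylphenoxy]-5-chloro-3-formyl-6-methylbenzoic acid
Product: 27 5-chloro-2-[2,4-dihydroxy-5-(methoxycarbonyl)-3,6-dimethylphenoxy]-3-formyl-4-hydroxy-6-methylbenzoic acid (CNP0210944.0)
Conditions: BCl3, C6HMe5, CH2Cl2, −78 to −20 °C; then H2O
Reagents that add atoms: none
Why: Lewis-acid cleavage of aryl benzyl ethers with pentamethylbenzene as a non-basic benzyl cation scavenger; it is chosen over hydrogenolysis because of the aryl chloride and the aldehyde, and the methyl ester and the diaryl ether are stable at this temperature.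

## Compound list

1 | methyl 2,4-dihydroxy-3,6-dimethylbenzoate (methyl beta-orsellinate) | COC(=O)c1c(C)cc(O)c(C)c1O | starting material
2 | methyl 5-formyl-2,4-dihydroxy-3,6-dimethylbenzoate | COC(=O)c1c(C)c(C=O)c(O)c(C)c1O | intermediate
3 | methyl 2,4-bis(benzyloxy)-5-formyl-3,6-dimethylbenzoate | COC(=O)c1c(C)c(C=O)c(OCc2ccccc2)c(C)c1OCc1ccccc1 | intermediate
4 | methyl 2,4-bis(benzyloxy)-5-(formyloxy)-3,6-dimethylbenzoate (not isolated) | COC(=O)c1c(C)c(OC=O)c(OCc2ccccc2)c(C)c1OCc1ccccc1 | intermediate
5 | methyl 2,4-bis(benzyloxy)-5-hydroxy-3,6-dimethylbenzoate | COC(=O)c1c(C)c(O)c(OCc2ccccc2)c(C)c1OCc1ccccc1 | intermediate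
6 | trichloroethylene | ClC=C(Cl)Cl | starting material
7 | methyl 2,4-bis(benzyloxy)-5-{[(E)-1,2-dichloroethenyl]oxy}-3,6-dimethylbenzoate | COC(=O)c1c(C)c(O/C(Cl)=C\Cl)c(OCc2ccccc2)c(C)c1OCc1ccccc1 | intermediate
8 | methyl 2,4-bis(benzyloxy)-5-[(chloroethynyl)oxy]-3,6-dimethylbenzoate (not isolated) | COC(=O)c1c(C)c(OC#CCl)c(OCc2ccccc2)c(C)c1OCc1ccccc1 | intermediate
9 | methyl 2,4-bis(benzyloxy)-5-[(lithioethynyl)oxy]-3,6-dimethylbenzoate (not isolated) | COC(=O)c1c(C)c(OC#C[Li])c(OCc2ccccc2)c(C)c1OCc1ccccc1 | intermediate
10 | lithium 3-[2,4-bis(benzyloxy)-5-(methoxycarbonyl)-3,6-dimethylphenoxy]prop-2-yn-1-olate (not isolated) | COC(=O)c1c(C)c(OC#CCO[Li])c(OCc2ccccc2)c(C)c1OCc1ccccc1 | intermediate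
11 | methyl 2,4-bis(benzyloxy)-5-{[3-(tert-butyldimethylsilyloxy)prop-1-yn-1-yl]oxy}-3,6-dimethylbenzoate | COC(=O)c1c(C)c(OC#CCO[Si](C)(C)C(C)(C)C)c(OCc2ccccc2)c(C)c1OCc1ccccc1 | intermediate
12 | propyne | CC#C | starting material
13 | trichloroacetyl chloride | O=C(Cl)C(Cl)(Cl)Cl | starting material
14 | 4,4-dichloro-3-methylcyclobut-2-en-1-one | CC1=CC(=O)C1(Cl)Cl | intermediate
15 | 4-chloro-3-methylcyclobut-2-en-1-one (racemic) | CC1=CC(=O)C1Cl | intermediate
16 | (E)-4-chloro-3-methylbuta-1,3-dien-1-one (not isolated) | O=C=C/C(C)=C/Cl | intermediate
17 | methyl 2,4-bis(benzyloxy)-5-({2-[(tert-butyldimethylsilyloxy)methyl]-4-[(E)-1-chloroprop-1-en-2-yl]-3-oxocyclobut-1-en-1-yl}oxy)-3,6-dimethylbenzoate (racemic, not isolated) | COC(=O)c1c(C)c(OC2=C(CO[Si](C)(C)C(C)(C)C)C(=O)C2/C(C)=C/Cl)c(OCc2ccccc2)c(C)c1OCc1ccccc1 | intermediate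
18 | methyl 2,4-bis(benzyloxy)-5-({(3E,5E)-2-[(tert-butyldimethylsilyloxy)methyl]-6-chloro-5-methyl-1-oxohexa-1,3,5-trien-3-yl}oxy)-3,6-dimethylbenzoate (not isolated) | COC(=O)c1c(C)c(O/C(C(CO[Si](C)(C)C(C)(C)C)=C=O)=C/C(C)=C/Cl)c(OCc2ccccc2)c(C)c1OCc1ccccc1 | intermediate
19 | methyl 2,4-bis(benzyloxy)-5-({2-[(tert-butyldimethylsilyloxy)methyl]-4-chloro-5-methyl-3-oxocyclohexa-1,5-dien-1-yl}oxy)-3,6-dimethylbenzoate (racemic, not isolated) | COC(=O)c1c(C)c(OC2=C(CO[Si](C)(C)C(C)(C)C)C(=O)C(Cl)C(C)=C2)c(OCc2ccccc2)c(C)c1OCc1ccccc1 | intermediate
20 | methyl 2,4-bis(benzyloxy)-5-[2-{[(tert-butyldimethylsilyl)oxy]methyl}-4-chloro-3-hydroxy-5-methylphenoxy]-3,6-dimethylbenzoate | COC(=O)c1c(C)c(Oc2cc(C)c(Cl)c(O)c2CO[Si](C)(C)C(C)(C)C)c(OCc2ccccc2)c(C)c1OCc1ccccc1 | intermediate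
21 | methyl 2,4-bis(benzyloxy)-5-[2-{[(tert-butyldimethylsilyl)oxy]methyl}-4-chloro-3-hydroxy-6-iodo-5-methylphenoxy]-3,6-dimethylbenzoate | COC(=O)c1c(C)c(Oc2c(I)c(C)c(Cl)c(O)c2CO[Si](C)(C)C(C)(C)C)c(OCc2ccccc2)c(C)c1OCc1ccccc1 | intermediate
22 | methyl 2,4-bis(benzyloxy)-5-[3-(benzyloxy)-2-{[(tert-butyldimethylsilyl)oxy]methyl}-4-chloro-6-iodo-5-methylphenoxy]-3,6-dimethylbenzoate | COC(=O)c1c(C)c(Oc2c(I)c(C)c(Cl)c(OCc3ccccc3)c2CO[Si](C)(C)C(C)(C)C)c(OCc2ccccc2)c(C)c1OCc1ccccc1 | intermediate
23 | methyl 2,4-bis(benzyloxy)-5-[3-(benzyloxy)-2-{[(tert-butyldimethylsilyl)oxy]methyl}-4-chloro-6-(chloromagnesio)-5-methylphenoxy]-3,6-dimethylbenzoate (not isolated) | COC(=O)c1c(C)c(Oc2c([Mg]Cl)c(C)c(Cl)c(OCc3ccccc3)c2CO[Si](C)(C)C(C)(C)C)c(OCc2ccccc2)c(C)c1OCc1ccccc1 | intermediate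
24 | 4-(benzyloxy)-2-[2,4-bis(benzyloxy)-5-(methoxycarbonyl)-3,6-dimethylphenoxy]-3-{[(tert-butyldimethylsilyl)oxy]methyl}-5-chloro-6-methylbenzoic acid | COC(=O)c1c(C)c(Oc2c(C(=O)O)c(C)c(Cl)c(OCc3ccccc3)c2CO[Si](C)(C)C(C)(C)C)c(OCc2ccccc2)c(C)c1OCc1ccccc1 | intermediate
25 | 4-(benzyloxy)-2-[2,4-bis(benzyloxy)-5-(methoxycarbonyl)-3,6-dimethylphenoxy]-5-chloro-3-(hydroxymethyl)-6-methylbenzoic acid | COC(=O)c1c(C)c(Oc2c(C(=O)O)c(C)c(Cl)c(OCc3ccccc3)c2CO)c(OCc2ccccc2)c(C)c1OCc1ccccc1 | intermediate
26 | 4-(benzyloxy)-2-[2,4-bis(benzyloxy)-5-(methoxycarbonyl)-3,6-dimethylphenoxy]-5-chloro-3-formyl-6-methylbenzoic acid | COC(=O)c1c(C)c(Oc2c(C(=O)O)c(C)c(Cl)c(OCc3ccccc3)c2C=O)c(OCc2ccccc2)c(C)c1OCc1ccccc1 | intermediate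
27 | 5-chloro-2-[2,4-dihydroxy-5-(methoxycarbonyl)-3,6-dimethylphenoxy]-3-formyl-4-hydroxy-6-methylbenzoic acid (CNP0210944.0) | COC(=O)c1c(C)c(Oc2c(C=O)c(O)c(Cl)c(C)c2C(=O)O)c(O)c(C)c1O | target

## Step count and least certain steps

Total step count: 14. Longest linear sequence: 12 steps (steps 1 to 5 and 8 to 14). The cyclobutenone branch (steps 6 and 7) joins at step 8.

**Step 8 (key step).** The aryloxyalkyne is less electron-rich than the alkoxy- and silyloxyalkynes usually used, so its addition to the vinylketene may be slow. That would leave time for ketene oligomerisation, for acylation of the product phenol by a second ketene, or for thermal decomposition of the chlorocyclobutenone before it opens.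

The fallback generates the same vinylketene photochemically, at a temperature where these side paths are slow, and sets out from 11. (E)-3-Chloro-2-methylprop-2-enoyl chloride F1, made from the corresponding acid with oxalyl chloride, would be converted with diazomethane into (E)-4-chloro-1-diazo-3-methylbut-3-en-2-one F2. Irradiation of F2 in the presence of 11 at room temperature should give vinylketene 16 by Wolff rearrangement. The (2+2) addition and, after gentle warming, the rest of the cascade would follow as in the main route, coming back at 20.

**Step 7.** The reduction may run on to the chlorine-free cyclobutenone. Alternatively the intermediate may be protonated at C2, which would move the double bond and leave chlorine on a vinylic carbon, and zinc salts may promote allylic migration of chlorine in 14.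

The fallback avoids the monochloride altogether and sets out from 14 and 11. Heating the two together should run the same cascade to the non-tautomerisable dienone methyl 2,4-bis(benzyloxy)-5-({2-[(tert-butyldimethylsilyloxy)methyl]-4,4-dichloro-5-methyl-3-oxocyclohexa-1,5-dien-1-yl}oxy)-3,6-dimethylbenzoate F3. Brief treatment with zinc in acetic acid would then remove one chlorine with aromatisation, coming back at 20.

**Step 5.** Butyllithium may add to the ring A methyl ester or deprotonate a benzylic position before the vinylic deprotonation and chlorine–lithium exchange are complete. The ynol ether may also be hydrated or rearranged to an acrylate during work-up.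

The fallback uses no organolithium reagent and sets out from 5, bypassing steps 4 and 5. tert-Butyl[(3,3-dibromoprop-2-en-1-yl)oxy]dimethylsilane F4, from (tert-butyldimethylsilyloxy)acetaldehyde with CBr4 and PPh3, would be coupled with 5 under CuI, 2,2'-bipyridine and K3PO4 in toluene. This should give methyl 2,4-bis(benzyloxy)-5-({(Z)-1-bromo-3-[(tert-butyldimethylsilyl)oxy]prop-1-en-1-yl}oxy)-3,6-dimethylbenzoate F5, and t-BuOK would eliminate HBr to come back at 11.

**Step 11.** Exchange at the electron-rich, doubly ortho-substituted iodide may be slow, which would give the Grignard reagent time to attack the ester, or the aryl anion may be protonated before it meets CO2.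

The fallback replaces the organomagnesium chemistry by catalysis and sets out from 22. Palladium-catalysed hydroxycarbonylation (Pd(OAc)2, Xantphos, CO, H2O, Et3N, DMF, 80 °C) should give the acid directly and comes back at 24. No new compound is made on the way.

## Further compounds

F1 | step 8 | (E)-3-chloro-2-methylprop-2-enoyl chloride | C/C(=C\Cl)C(=O)Cl
F2 | step 8 | (E)-4-chloro-1-diazo-3-methylbut-3-en-2-one | Cl/C=C(\C)C(=O)C=[N+]=[N-]
F3 | step 7 | methyl 2,4-bis(benzyloxy)-5-({2-[(tert-butyldimethylsilyloxy)methyl]-4,4-dichloro-5-methyl-3-oxocyclohexa-1,5-dien-1-yl}oxy)-3,6-dimethylbenzoate | COC(=O)c1c(C)c(OC2=C(CO[Si](C)(C)C(C)(C)C)C(=O)C(Cl)(Cl)C(C)=C2)c(OCc2ccccc2)c(C)c1OCc1ccccc1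
F4 | step 5 | tert-butyl[(3,3-dibromoprop-2-en-1-yl)oxy]dimethylsilane | CC(C)(C)[Si](C)(C)OCC=C(Br)Br
F5 | step 5 | methyl 2,4-bis(benzyloxy)-5-({(Z)-1-bromo-3-[(tert-butyldimethylsilyl)oxy]prop-1-en-1-yl}oxy)-3,6-dimethylbenzoate | COC(=O)c1c(C)c(O/C(Br)=C/CO[Si](C)(C)C(C)(C)C)c(OCc2ccccc2)c(C)c1OCc1ccccc1
F0 | step 11 | none | none
A1 | alternative 1 | benzyl 4-[2,4-bis(benzyloxy)-5-(methoxycarbonyl)-3,6-dimethylphenoxy]-6-methyl-2-oxo-2H-pyran-5-carboxylate | CC1=C(C(=O)OCc2ccccc2)C(Oc2c(C)c(C(=O)OC)c(OCc3ccccc3)c(C)c2OCc2ccccc2)=CC(=O)O1
A2 | alternative 1 | 2-chloro-1,1-dimethoxyethene | COC(OC)=CCl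
A3 | alternative 1 | benzyl 2-[2,4-bis(benzyloxy)-5-(methoxycarbonyl)-3,6-dimethylphenoxy]-5-chloro-4-methoxy-6-methylbenzoate | COc1c(Cl)c(C)c(C(=O)OCc2ccccc2)c(Oc2c(C)c(C(=O)OC)c(OCc3ccccc3)c(C)c2OCc2ccccc2)c1
A4 | alternative 2 | tert-butyl 4-(benzyloxy)-5-chloro-3-(1,3-dioxolan-2-yl)-2-hydroxy-6-methylbenzoate | Oc1c(C2OCCO2)c(OCc2ccccc2)c(Cl)c(C)c1C(=O)OC(C)(C)C
A5 | alternative 2 | methyl 2-[3-(benzyloxy)-6-(tert-butoxycarbonyl)-4-chloro-2-(1,3-dioxolan-2-yl)-5-methylphenoxy]but-2-enoate (E/Z mixture) | CC=C(Oc1c(C2OCCO2)c(OCc2ccccc2)c(Cl)c(C)c1C(=O)OC(C)(C)C)C(=O)OC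
A6 | alternative 2 | methyl 3-oxopentanoate | CCC(=O)CC(=O)OC
A7 | alternative 2 | methyl 5-[3-(benzyloxy)-6-(tert-butoxycarbonyl)-4-chloro-2-(1,3-dioxolan-2-yl)-5-methylphenoxy]-3,6-dimethyl-2,4-dioxocyclohexane-1-carboxylate (mixture of diastereomers and enol tautomers) | COC(=O)C1C(C)C(Oc2c(C3OCCO3)c(OCc3ccccc3)c(Cl)c(C)c2C(=O)OC(C)(C)C)C(=O)C(C)C1=O
A8 | alternative 3 | 4-chloro-3-methoxy-5-methyl-2-(trimethylsilyl)phenyl trifluoromethanesulfonate | COc1c(Cl)c(C)cc(OS(=O)(=O)C(F)(F)F)c1[Si](C)(C)C
A9 | alternative 3 | 4-chloro-3-methoxy-5-methylbenzyne | COC1=C(Cl)C(C)=CC#C1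
A10 | alternative 3 | 2-[2,4-bis(benzyloxy)-5-(methoxycarbonyl)-3,6-dimethylphenoxy]-5-chloro-6-methoxy-4-methylbenzoic acid | COC(=O)c1c(C)c(Oc2cc(C)c(Cl)c(OC)c2C(=O)O)c(OCc2ccccc2)c(C)c1OCc1ccccc1
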